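Ring B, the dioxane, is traced back to a strained oxetane: C2, C3, the CH2OH carbon and an oxygen on benzylic C2 make up a 2-aryl-3-aryloxyoxetane, whose benzylic C–O bond is later exchanged for a bond to the ring A phenol oxygen (O1–C2), releasing CH2OH. One Paternò–Büchi photocycloaddition of O-acetylvanillin with an aryl vinyl ether forms C2–C3, the O–CH2 bond and the four-membered ring, and sets C3. Because C2 is re-set to trans when the oxetane opens, only C3 needs control; the vinyl ether therefore carries a camphanoyl auxiliary on the neighbouring ring A oxygen and a nitrile as the masked side-chain carbon.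

Key step: step 4

**Remarks on the chemistry (assumptions and design choices)**

- Labels: ring A is the benzo ring that carries the side chain; ring B is the 1,4-dioxane with O1, C2 (aryl), C3 (CH2OH) and O4; ring C is the 4-hydroxy-3-methoxyphenyl ring. The side chain sits on C6, para to the ring A carbon that bears O1. The target is (2R,3R), trans.
- Assumption: the sense in which the camphanoyl group biases the aryloxy carbon cannot be predicted with confidence. The route uses camphanic chloride as the enantiomer that delivers the drawn configuration at C3; both enantiomers are commercial.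
- No Lewis acid is placed on the aldehyde oxygen. It would remove the n,π* triplet on which oxetane formation depends, it could steer only C2 (which is erased later), and it would ionise both the vinyl ether and the oxetane. The chiral element is therefore built into the alkene partner, next to the carbon that becomes C3.
- The second ring A oxygen is introduced only after O-vinylation. A silyl or acyl group on a half-protected catechol can move between the two oxygens and blur which oxygen ends up on C3.

**Route**

Step 1
Reactants: 1 4-bromo-3-hydroxybenzonitrile; 2 vinyl acetate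
Product: 3 4-bromo-3-(vinyloxy)benzonitrile
Conditions: [Ir(cod)Cl]2 (1 mol%), Na2CO3 (0.6 equiv), toluene, 100 °C
Reagents that add atoms: vinyl acetate (2), C=COC(C)=O
Why: Iridium-catalysed transfer vinylation of a phenol, in which the phenoxide adds to iridium-bound vinyl acetate and acetate is lost, fixes the vinyl group on the oxygen meta to the nitrile before a second ring A oxygen exists; no stereocentre is formed.

Step 2
Reactants: 3 4-bromo-3-(vinyloxy)benzonitrile
Product: 5 4-hydroxy-3-(vinyloxy)benzonitrile, via pinacol boronate 4 (not isolated)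
Conditions: Pd(dppf)Cl2 (3 mol%), B2pin2, KOAc, 1,4-dioxane, 85 °C; then NaBO3·4H2O, THF/H2O, rt; neutral work-up, used at once
Reagents that add atoms: bis(pinacolato)diboron, CC1(C)OB(OC1(C)C)B1OC(C)(C)C(C)(C)O1 (boron of 4); sodium perborate NaBO3·4H2O, [Na+].[O-]OB=O (phenol oxygen of 5)
Why: Miyaura borylation of the C–Br bond followed by perborate oxidation (aryl shift from boron to oxygen) should deliver the phenol para to the nitrile under near-neutral conditions that leave vinyl ether and nitrile alone; no stereocentre is formed.

Step 3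
Reactants: 5 4-hydroxy-3-(vinyloxy)benzonitrile; 6 camphanic chloride (enantiomer as required to give 9 in step 4)
Product: 7 4-cyano-2-(vinyloxy)phenyl camphanate
Conditions: Et3N, DMAP (5 mol%), CH2Cl2, 0 °C
Reagents that add atoms: camphanic chloride (6), ClC(=O)C12CCC(C)(C(=O)O1)C2(C)C
Why: DMAP-catalysed O-acylation of the phenol caps the acidic O–H that would quench a triplet aldehyde and places the two fixed stereocentres of the auxiliary beside the vinyl ether; no new stereocentre is formed.

Step 4
Reactants: 7 4-cyano-2-(vinyloxy)phenyl camphanate; 8 4-formyl-2-methoxyphenyl acetate (O-acetylvanillin)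
Product: 9 4-cyano-2-{[(2S,3R)-2-(4-acetoxy-3-methoxyphenyl)oxetan-3-yl]oxy}phenyl camphanate (trans oxetane)
Conditions: hν (350 nm, Pyrex), degassed PhCF3, −20 °C, 7 in excess (recovered); chromatography on Et3N-deactivated SiO2
Reagents that add atoms: none
Why: Proposed new method: the n,π* triplet of aldehyde 8 adds through its oxygen to the unsubstituted vinyl carbon of 7 to give a triplet 1,4-biradical (benzylic ketyl carbon and α-aryloxy carbon) that, after intersystem crossing, closes the oxetane by C2–C3 radical recombination, so the ring is made by O–CH2 bond formation followed by 1,4-biradical coupling. The closest known reaction type is the Paternò–Büchi cycloaddition of aromatic aldehydes with enol ethers to 3-alkoxyoxetanes; steering the aryloxy carbon with a chiral acyl group on the neighbouring phenolic oxygen has not been shown. C3 is fixed by the face of the planar α-aryloxy radical that the ketyl carbon reaches, and the rigid camphanoyl bicycle, held roughly perpendicular to ring A right beside that radical, should shield one face; C2 arises in the same bond formation (trans shown) and needs no control because step 5 re-sets it, so a cis C2 epimer of the same C3 configuration would converge. The step needs oxygen-to-CH2 regiochemistry, secured by the oxygen-stabilised radical and by keeping electron transfer from the electron-poor vinyl ether uphill in a non-polar solvent, and it needs face selectivity at C3, secured by the auxiliary and backed by removal of the C3-epimeric diastereomers on chromatography. Acyl caps on both phenols avoid hydrogen-transfer quenching of the triplet, and the acetoxy group (unlike an alkoxy or silyloxy group) keeps the lowest triplet of the aldehyde n,π*-like.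

Step 5
Reactants: 9 trans oxetane
Product: 12 (2R,3R)-2-(4-hydroxy-3-methoxyphenyl)-3-(hydroxymethyl)-2,3-dihydro-1,4-benzodioxine-6-carbonitrile, via bisphenol oxetane 10 (not isolated), via para-quinone methide 11 (not isolated)
Conditions: K2CO3, MeOH, 0 °C to rt; AcOH, extractive work-up; then CSA (10 mol%), MeCN, rt
Reagents that add atoms: none
Why: Carbonate-mediated methanolysis removes both aryl esters, ionisation of the strained benzylic C2–O bond (phenoxide push, completed by acid) gives the para-quinone methide, and the ring A phenol para to the nitrile adds to it in a 6-exo-trig oxa-Michael closure (the known phenol opening of an oxetane to a 1,4-benzodioxane); reversible ionisation at C2 should let the ring settle as the diequatorial trans isomer, so C2 becomes R while C3 is untouched.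

Step 6
Reactants: 12 benzodioxane nitrile
Product: 14 (2R,3R)-2-(4-hydroxy-3-methoxyphenyl)-3-(hydroxymethyl)-2,3-dihydro-1,4-benzodioxine-6-carbaldehyde, via aldimine 13 (not isolated)
Conditions: iBu2AlH (4.5 equiv), CH2Cl2/THF, −78 to 0 °C; then 1 M aq. HCl, 0 °C
Reagents that add atoms: water, O
Why: Partial hydride reduction of a nitrile stops at the N-aluminium aldimine, which is hydrolysed to the aldehyde on acidic work-up while phenol and alcohol are carried as aluminium alkoxides; no stereocentre is touched.

Step 7
Reactants: 14 benzodioxane aldehyde; 15 malonic acid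
Product: 17 (2E)-3-[(2R,3R)-2-(4-hydroxy-3-methoxyphenyl)-3-(hydroxymethyl)-2,3-dihydro-1,4-benzodioxin-6-yl]prop-2-enoic acid, via arylidenemalonic acid 16 (not isolated)
Conditions: pyridine, piperidine (0.1 equiv), 70 °C
Reagents that add atoms: malonic acid (15), O=C(O)CC(=O)O
Why: Knoevenagel–Doebner condensation, in which amine-catalysed condensation with malonic acid is followed by decarboxylation in pyridine, should give the thermodynamically favoured E acid; C2 and C3 are not involved.

**Compound list**

1 | 4-bromo-3-hydroxybenzonitrile | N#Cc1ccc(Br)c(O)c1 | starting material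
2 | vinyl acetate | C=COC(C)=O | starting material
3 | 4-bromo-3-(ethenyloxy)benzonitrile | C=COc1cc(C#N)ccc1Br | intermediate
4 | 3-(ethenyloxy)-4-(4,4,5,5-tetramethyl-1,3,2-dioxaborolan-2-yl)benzonitrile | C=COc1cc(C#N)ccc1B1OC(C)(C)C(C)(C)O1 | intermediate (not isolated)
5 | 3-(ethenyloxy)-4-hydroxybenzonitrile | C=COc1cc(C#N)ccc1O | intermediate
6 | camphanic chloride, 4,7,7-trimethyl-3-oxo-2-oxabicyclo[2.2.1]heptane-1-carbonyl chloride (one enantiomer; hand of the camphanoyl group not drawn in 6, 7, 9 or F7) | ClC(=O)C12CCC(C)(C(=O)O1)C2(C)C | starting material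
7 | 4-cyano-2-(ethenyloxy)phenyl 4,7,7-trimethyl-3-oxo-2-oxabicyclo[2.2.1]heptane-1-carboxylate | C=COc1cc(C#N)ccc1OC(=O)C12CCC(C)(C(=O)O1)C2(C)C | intermediate (key-step precursor)
8 | 4-formyl-2-methoxyphenyl acetate (O-acetylvanillin) | COc1cc(C=O)ccc1OC(C)=O | starting material (key-step precursor)
9 | 4-cyano-2-{[(2S,3R)-2-(4-acetoxy-3-methoxyphenyl)oxetan-3-yl]oxy}phenyl 4,7,7-trimethyl-3-oxo-2-oxabicyclo[2.2.1]heptane-1-carboxylate (trans oxetane) | COc1cc([C@@H]2OC[C@H]2Oc2cc(C#N)ccc2OC(=O)C23CCC(C)(C(=O)O2)C3(C)C)ccc1OC(C)=O | intermediate (key-step product)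
10 | 4-hydroxy-3-{[(2S,3R)-2-(4-hydroxy-3-methoxyphenyl)oxetan-3-yl]oxy}benzonitrile | COc1cc([C@@H]2OC[C@H]2Oc2cc(C#N)ccc2O)ccc1O | intermediate (not isolated)
11 | 4-hydroxy-3-{[(2S)-1-hydroxy-3-(3-methoxy-4-oxocyclohexa-2,5-dien-1-ylidene)propan-2-yl]oxy}benzonitrile (para-quinone methide; same spatial arrangement at the aryloxy carbon as C3 of 9, the descriptor changes only through the priority rules) | COC1=CC(=C[C@@H](CO)Oc2cc(C#N)ccc2O)C=CC1=O | intermediate (not isolated)
12 | (2R,3R)-2-(4-hydroxy-3-methoxyphenyl)-3-(hydroxymethyl)-2,3-dihydro-1,4-benzodioxine-6-carbonitrile | COc1cc([C@H]2Oc3ccc(C#N)cc3O[C@@H]2CO)ccc1O | intermediate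
13 | (2R,3R)-2-(4-hydroxy-3-methoxyphenyl)-3-(hydroxymethyl)-6-(iminomethyl)-2,3-dihydro-1,4-benzodioxine (formed as its N-aluminium derivative) | COc1cc([C@H]2Oc3ccc(C=N)cc3O[C@@H]2CO)ccc1O | intermediate (not isolated)
14 | (2R,3R)-2-(4-hydroxy-3-methoxyphenyl)-3-(hydroxymethyl)-2,3-dihydro-1,4-benzodioxine-6-carbaldehyde | COc1cc([C@H]2Oc3ccc(C=O)cc3O[C@@H]2CO)ccc1O | intermediate
15 | malonic acid | O=C(O)CC(=O)O | starting material
16 | 2-{[(2R,3R)-2-(4-hydroxy-3-methoxyphenyl)-3-(hydroxymethyl)-2,3-dihydro-1,4-benzodioxin-6-yl]methylidene}propanedioic acid | COc1cc([C@H]2Oc3ccc(C=C(C(=O)O)C(=O)O)cc3O[C@@H]2CO)ccc1O | intermediate (not isolated)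
17 | (2E)-3-[(2R,3R)-2-(4-hydroxy-3-methoxyphenyl)-3-(hydroxymethyl)-2,3-dihydro-1,4-benzodioxin-6-yl]prop-2-enoic acid | COc1cc([C@H]2Oc3ccc(/C=C/C(=O)O)cc3O[C@@H]2CO)ccc1O | target

**Step count**

Total: 7 steps. Longest linear sequence: 7 steps (1 to 17); compounds 2, 6, 8 and 15 are purchased.

**Steps most likely to fail**

1. Step 4 (proposed new method). What may go wrong: the auxiliary gives too weak a facial bias at the aryloxy carbon and the C3-epimeric diastereomers do not separate, or the aldehyde triplet adds inefficiently. The fallback uses only known chemistry, sets out from 8 and comes back at 12.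
   - 3,4-Dihydroxybenzonitrile F1 is alkylated at its more acidic 4-hydroxyl (MOMCl, K2CO3, acetone) to 3-hydroxy-4-(methoxymethoxy)benzonitrile F2.
   - F2 is O-alkylated with (4S)-4-benzyl-3-(bromoacetyl)oxazolidin-2-one F3 (K2CO3, acetone) to the aryloxyacetyl imide F4.
   - An Evans syn-aldol reaction of F4 (Bu2BOTf, iPr2NEt, CH2Cl2, −78 °C) with aldehyde 8 should give the aldol adduct F5. The (4S) auxiliary fixes the aryloxy carbon in the configuration that becomes C3 R.
   - LiBH4 in THF removes the auxiliary and the aryl acetate to give the triol F6.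
   - HCl in MeOH cleaves the MOM ether, ionises the benzylic alcohol and closes ring B through the same quinone methide to the trans isomer, which is 12. The configuration of the benzylic carbinol is of no consequence.

2. Step 5. What may go wrong: the quinone methide is lost to solvent capture or oligomerisation before ring A closes, or the oxetane opens at its CH2 carbon. The fallback separates the events, sets out from 9 and comes back at 12.
   - Acid-catalysed hydrolytic opening (TsOH·H2O cat., THF/H2O, rt) while both phenols are still acylated should give the acyclic benzylic alcohol diester F7. Water captures the benzylic cation and both C1 epimers serve.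
   - K2CO3 in MeOH removes both esters to give the tetraol F8.
   - The known acid-catalysed dehydrative cyclisation of such 1-aryl-2-aryloxypropane-1,3-diols (CSA, MeCN) closes ring B to the trans isomer 12.

3. Step 7. What may go wrong: in the warm amine medium the ring C phenoxide reopens ring B, and the quinone methide is captured by malonate or piperidine. The fallback is base-free, sets out from 14 and comes back at 17.
   - Wittig olefination with the stabilised ylide Ph3P=CHCO2tBu (toluene, rt) should give the E tert-butyl ester F9.
   - TFA in CH2Cl2 with anisole as cation trap removes the tert-butyl group to give 17.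

**Further compounds**

F1 | step 4 | 3,4-dihydroxybenzonitrile | N#Cc1ccc(O)c(O)c1
F2 | step 4 | 3-hydroxy-4-(methoxymethoxy)benzonitrile | COCOc1ccc(C#N)cc1O
F3 | step 4 | (4S)-4-benzyl-3-(bromoacetyl)-1,3-oxazolidin-2-one | O=C1OC[C@H](Cc2ccccc2)N1C(=O)CBr
F4 | step 4 | (4S)-4-benzyl-3-{[5-cyano-2-(methoxymethoxy)phenoxy]acetyl}-1,3-oxazolidin-2-one | O=C1OC[C@H](Cc2ccccc2)N1C(=O)COc1cc(C#N)ccc1OCOC
F5 | step 4 | 4-{(1R,2S)-3-[(4S)-4-benzyl-2-oxo-1,3-oxazolidin-3-yl]-2-[5-cyano-2-(methoxymethoxy)phenoxy]-1-hydroxy-3-oxopropyl}-2-methoxyphenyl acetate | O=C1OC[C@H](Cc2ccccc2)N1C(=O)[C@@H](Oc1cc(C#N)ccc1OCOC)[C@H](O)c1ccc(OC(C)=O)c(OC)c1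
F6 | step 4 | 3-{[(1R,2R)-1,3-dihydroxy-1-(4-hydroxy-3-methoxyphenyl)propan-2-yl]oxy}-4-(methoxymethoxy)benzonitrile | OC[C@@H](Oc1cc(C#N)ccc1OCOC)[C@H](O)c1ccc(O)c(OC)c1
F7 | step 5 | 4-{(2R)-2-[5-cyano-2-(camphanoyloxy)phenoxy]-1,3-dihydroxypropyl}-2-methoxyphenyl acetate (both C1 epimers) | COc1cc(C(O)[C@@H](CO)Oc2cc(C#N)ccc2OC(=O)C23CCC(C)(C(=O)O2)C3(C)C)ccc1OC(C)=O
F8 | step 5 | 4-hydroxy-3-{[(2R)-1,3-dihydroxy-1-(4-hydroxy-3-methoxyphenyl)propan-2-yl]oxy}benzonitrile (both C1 epimers) | COc1cc(C(O)[C@@H](CO)Oc2cc(C#N)ccc2O)ccc1O
F9 | step 7 | tert-butyl (2E)-3-[(2R,3R)-2-(4-hydroxy-3-methoxyphenyl)-3-(hydroxymethyl)-2,3-dihydro-1,4-benzodioxin-6-yl]prop-2-enoate | COc1cc([C@H]2Oc3ccc(/C=C/C(=O)OC(C)(C)C)cc3O[C@@H]2CO)ccc1O
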